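**Retrosynthetic overview**

1. The target is a 3,3''-biflavanone with both pyranone rings 2,3-cis (2R,3R in each); unit A is the 5,7-dihydroxy half, unit B the 5-hydroxy-7-methoxy half (PMB = 4-methoxybenzyl). The enabling feature is that in each pyranone the fragment O1–C2(H)–(4-methoxyphenyl) is a PMB ether of the ring-A phenol, and its C2–H bond, activated by O1 and the anisyl ring, lies six atoms from C3, the carbon alpha to the C4 ketone.
2. Both C2–C3 bonds are therefore cut to "carbenoid at C3 plus PMB-ether C–H". The precursor of the first closure is the achiral, open-chain 2-diazo-1,4-diketone 13 with five PMB ethers: two become the C2-aryl units, three stay as protecting groups.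
3. Ring order: the pyranone of unit B closes first by enantioselective dirhodium-catalysed 1,6 C–H insertion (sets C2 and C3 of unit B). Diazo transfer to the remaining CH2 and the same insertion then close the pyranone of unit A.
4. Compound 13 comes from two phloroacetophenones, each etherified one PMB group at a time (free phenol first, chelated phenol last): Claisen acetylation of one, alpha-bromination of the other, C-alkylation (forms the C3–C3'' bond), deacetylative diazo transfer.
5. Hydrogenolysis of the three spectator PMB ethers ends the route.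

Key step: step 10

Assumption: Rh2(S-PTTL)4 (dirhodium tetrakis[N-phthaloyl-(S)-tert-leucinate]) is taken as the catalyst antipode that leads to the (2R,3R) series; if the first insertion shows the opposite sense, Rh2(R-PTTL)4 is used in steps 10 and 12.

**Route**

Step 1
Reactants: 1 1-(2,6-dihydroxy-4-methoxyphenyl)ethan-1-one; 2 4-methoxybenzyl chloride
Product: 3 1-[2-hydroxy-4-methoxy-6-(4-methoxybenzyloxy)phenyl]ethan-1-one
Conditions: K2CO3 (1.1 equiv), 2 (1.05 equiv), n-Bu4NI (cat.), acetone, reflux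
Reagents that add atoms: none
Why: Williamson etherification: one of the two equivalent ortho phenols is alkylated under mild conditions, after which the remaining phenol is held in a hydrogen bond to the ketone and should react much more slowly, so that monoalkylation is expected (any diether formed is compound 4 and is carried on).

Step 2
Reactants: 3 1-[2-hydroxy-4-methoxy-6-(4-methoxybenzyloxy)phenyl]ethan-1-one; 2 4-methoxybenzyl chloride
Product: 4 1-[4-methoxy-2,6-bis(4-methoxybenzyloxy)phenyl]ethan-1-one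
Conditions: K2CO3, n-Bu4NI (cat.), DMF, 70 °C
Reagents that add atoms: none
Why: Williamson etherification of the chelated phenol, which needs the dipolar solvent, warming and iodide catalysis; the two ortho PMB ethers of unit B that result are homotopic, so the later C–H insertion needs no choice between them.

Step 3
Reactants: 4 1-[4-methoxy-2,6-bis(4-methoxybenzyloxy)phenyl]ethan-1-one
Product: 5 1-[4-methoxy-2,6-bis(4-methoxybenzyloxy)phenyl]butane-1,3-dione
Conditions: NaH, THF, 65 °C; AcOH quench
Reagents that add atoms: ethyl acetate, CCOC(C)=O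
Why: Crossed Claisen condensation of the methyl ketone enolate with ethyl acetate, driven by formation of the diketonate; the acetyl group is a traceless activator for the later diazo transfer.

Step 4
Reactants: 6 1-(2,4,6-trihydroxyphenyl)ethan-1-one; 2 4-methoxybenzyl chloride
Product: 7 1-[2,6-dihydroxy-4-(4-methoxybenzyloxy)phenyl]ethan-1-one
Conditions: K2CO3 (1.0 equiv), n-Bu4NI (cat.), DMF, 0 °C to rt, slow addition of 2 (1.0 equiv)
Reagents that add atoms: none
Why: Williamson etherification: the 4-hydroxyl, para to the acetyl group, is the most acidic one and the only one not hydrogen-bonded to the ketone, so one equivalent of base and halide should alkylate it first (diether 8 formed by over-alkylation is the product of step 5 and is combined with it).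

Step 5
Reactants: 7 1-[2,6-dihydroxy-4-(4-methoxybenzyloxy)phenyl]ethan-1-one; 2 4-methoxybenzyl chloride
Product: 8 1-[2-hydroxy-4,6-bis(4-methoxybenzyloxy)phenyl]ethan-1-one
Conditions: K2CO3 (1.1 equiv), 2 (1.05 equiv), n-Bu4NI (cat.), acetone, reflux
Reagents that add atoms: none
Why: Williamson etherification of one of the two equivalent ortho phenols under mild conditions; the other stays chelated to the ketone and is left for the more forcing step 6.

Step 6
Reactants: 8 1-[2-hydroxy-4,6-bis(4-methoxybenzyloxy)phenyl]ethan-1-one; 2 4-methoxybenzyl chloride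
Product: 9 1-[2,4,6-tris(4-methoxybenzyloxy)phenyl]ethan-1-one
Conditions: K2CO3, n-Bu4NI (cat.), DMF, 70 °C
Reagents that add atoms: none
Why: Williamson etherification of the last, chelated phenol under forcing conditions, as known for the tribenzyl ether of this ketone; the two ortho PMB ethers of unit A are now homotopic.

Step 7
Reactants: 9 1-[2,4,6-tris(4-methoxybenzyloxy)phenyl]ethan-1-one
Product: 11 2-bromo-1-[2,4,6-tris(4-methoxybenzyloxy)phenyl]ethan-1-one, via trimethylsilyl enol ether 10 (not isolated)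
Conditions: LiN(SiMe3)2, Me3SiCl, THF, −78 °C; then NBS, −78 to 0 °C; aqueous work-up
Reagents that add atoms: N-bromosuccinimide, O=C1CCC(=O)N1Br; chlorotrimethylsilane, C[Si](C)(C)Cl (its silyl group is in 10 only)
Why: Alpha-bromination of a silyl enol ether: the enol carbon should react with NBS faster than the electron-rich ring, and the non-acidic conditions spare the PMB ethers.

Step 8
Reactants: 5 1-[4-methoxy-2,6-bis(4-methoxybenzyloxy)phenyl]butane-1,3-dione; 11 2-bromo-1-[2,4,6-tris(4-methoxybenzyloxy)phenyl]ethan-1-one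
Product: 12 2-acetyl-1-[4-methoxy-2,6-bis(4-methoxybenzyloxy)phenyl]-4-[2,4,6-tris(4-methoxybenzyloxy)phenyl]butane-1,4-dione (racemic)
Conditions: K2CO3, acetone, rt
Reagents that add atoms: none
Why: SN2 C-alkylation of the stabilized 1,3-diketone enolate by the primary alpha-bromoketone; it forms the future C3–C3'' bond.

Step 9
Reactants: 12 2-acetyl-1-[4-methoxy-2,6-bis(4-methoxybenzyloxy)phenyl]-4-[2,4,6-tris(4-methoxybenzyloxy)phenyl]butane-1,4-dione
Product: 13 2-diazo-1-[4-methoxy-2,6-bis(4-methoxybenzyloxy)phenyl]-4-[2,4,6-tris(4-methoxybenzyloxy)phenyl]butane-1,4-dione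
Conditions: 4-acetamidobenzenesulfonyl azide, DBU, MeCN, 0 °C to rt
Reagents that add atoms: 4-acetamidobenzenesulfonyl azide, CC(=O)Nc1ccc(cc1)S(=O)(=O)N=[N+]=[N-]
Why: Deacylative Regitz diazo transfer: the triazoline should fragment with loss of the unhindered acetyl group (not the shielded, electron-rich 2,6-dialkoxybenzoyl group), which places the diazo group only at the carbon alpha to unit B's ketone.

Step 10
Reactants: 13 2-diazo-1-[4-methoxy-2,6-bis(4-methoxybenzyloxy)phenyl]-4-[2,4,6-tris(4-methoxybenzyloxy)phenyl]butane-1,4-dione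
Product: 14 (2R,3R)-7-methoxy-5-(4-methoxybenzyloxy)-2-(4-methoxyphenyl)-3-{2-oxo-2-[2,4,6-tris(4-methoxybenzyloxy)phenyl]ethyl}chroman-4-one (2,3-cis)
Conditions: Rh2(S-PTTL)4 (1 mol%), CH2Cl2, −40 to 0 °C, slow addition of 13
Reagents that add atoms: none
Why: Loss of N2 at the dirhodium centre gives an electrophilic carbenoid at C3 of unit B, and the hydridic C–H of an ortho PMB ether adds across it in a concerted, asynchronous three-centre insertion that forms the C2–C3 bond and the C3–H bond and closes the pyranone of unit B. The closest known reaction type is the dirhodium-carboxylate-catalysed intramolecular C–H insertion of 2-diazo-1-(2-alkoxyaryl)alkan-1-ones next to the ether oxygen, which gives 2,3-cis chroman-4-ones under kinetic control and is enantioselective with chiral carboxylate ligands. The ring closes as a 1,6-insertion through a six-membered chair-like transition state; a 1,5-insertion is impossible because the fifth atom is the ether oxygen. C2 arises from the benzylic CH2 with retention, the chiral ligand sphere choosing one of its two enantiotopic hydrogens (2R), and C3 is the former carbenoid carbon, set in the same event with its side chain cis to the anisyl group because both point away from the ligand wall (3R). The step needs insertion to beat 1,2-hydride shift from the neighbouring CH2, ether-oxygen attack followed by [1,2]-benzyl shift, and 1,7-insertion into the ethers of unit A; the CH2 is deactivated towards hydride migration by its own ketone, dirhodium carboxylates at low temperature should favour insertion into this doubly activated C–H over ylide chemistry, and the seven-membered alternative is slower. The two ortho PMB ethers of the reacting ring are homotopic, so no choice between them is needed and the unreacted one becomes the 5-O-PMB group.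

Step 11
Reactants: 14 (2R,3R)-7-methoxy-5-(4-methoxybenzyloxy)-2-(4-methoxyphenyl)-3-{2-oxo-2-[2,4,6-tris(4-methoxybenzyloxy)phenyl]ethyl}chroman-4-one
Product: 16 (2R,3R)-3-{1-diazo-2-oxo-2-[2,4,6-tris(4-methoxybenzyloxy)phenyl]ethyl}-7-methoxy-5-(4-methoxybenzyloxy)-2-(4-methoxyphenyl)chroman-4-one, via trifluoroacetyl diketone 15 (not isolated)
Conditions: LiN(SiMe3)2, THF, −78 °C; CF3CO2CH2CF3; AcOH quench; then 4-acetamidobenzenesulfonyl azide, Et3N, H2O (1 equiv), MeCN, rt
Reagents that add atoms: 2,2,2-trifluoroethyl trifluoroacetate, O=C(OCC(F)(F)F)C(F)(F)F (its CF3CO group is in 15 only); 4-acetamidobenzenesulfonyl azide, CC(=O)Nc1ccc(cc1)S(=O)(=O)N=[N+]=[N-]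
Why: Detrifluoroacetylative diazo transfer: the amide base should deprotonate the less hindered side-chain CH2 kinetically and not the tertiary ring C3–H, C-trifluoroacetylation activates that carbon alone, and sulfonyl azide with Et3N then delivers N2 with loss of the trifluoroacetyl group under conditions too mild to epimerize the cis C3 centre.

Step 12
Reactants: 16 (2R,3R)-3-{1-diazo-2-oxo-2-[2,4,6-tris(4-methoxybenzyloxy)phenyl]ethyl}-7-methoxy-5-(4-methoxybenzyloxy)-2-(4-methoxyphenyl)chroman-4-one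
Product: 17 (2R,3R,2''R,3''R)-7''-methoxy-5,7,5''-tris(4-methoxybenzyloxy)-2,2''-bis(4-methoxyphenyl)-[3,3''-bichromane]-4,4''-dione
Conditions: Rh2(S-PTTL)4 (1 mol%), CH2Cl2, −40 to 0 °C
Reagents that add atoms: none
Why: The same dirhodium-catalysed 1,6 C–H insertion, now next to unit A's ketone: the same catalyst antipode should again select the hydrogen leading to 2R and place the anisyl group cis to the C3 substituent (3R), the near-C2-symmetric product being expected as the matched case, while the only beta-hydrogen (tertiary C3–H of unit B) is deactivated towards 1,2-shift by its ketone.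

Step 13
Reactants: 17 (2R,3R,2''R,3''R)-7''-methoxy-5,7,5''-tris(4-methoxybenzyloxy)-2,2''-bis(4-methoxyphenyl)-[3,3''-bichromane]-4,4''-dione
Product: 18 (2R,3R,2''R,3''R)-5,7,5''-trihydroxy-7''-methoxy-2,2''-bis(4-methoxyphenyl)-[3,3''-bichromane]-4,4''-dione
Conditions: H2 (1 atm), Pd/C (palladium on carbon), EtOAc, rt
Reagents that add atoms: none
Why: Catalytic hydrogenolysis should cleave the three acyclic aryl PMB ethers under neutral conditions that cannot enolize C3 or C3''; the two cyclic benzylic C2–O bonds are hindered and ring-constrained and should be slower, so the reaction is stopped after three equivalents of H2.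

**Compound list**

1 | 1-(2,6-dihydroxy-4-methoxyphenyl)ethan-1-one | CC(=O)c1c(O)cc(OC)cc1O | starting material
2 | 4-methoxybenzyl chloride | COc1ccc(CCl)cc1 | starting material
3 | 1-[2-hydroxy-4-methoxy-6-(4-methoxybenzyloxy)phenyl]ethan-1-one | CC(=O)c1c(O)cc(OC)cc1OCc1ccc(OC)cc1 | intermediate
4 | 1-[4-methoxy-2,6-bis(4-methoxybenzyloxy)phenyl]ethan-1-one | CC(=O)c1c(OCc2ccc(OC)cc2)cc(OC)cc1OCc1ccc(OC)cc1 | intermediate
5 | 1-[4-methoxy-2,6-bis(4-methoxybenzyloxy)phenyl]butane-1,3-dione | CC(=O)CC(=O)c1c(OCc2ccc(OC)cc2)cc(OC)cc1OCc1ccc(OC)cc1 | intermediate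
6 | 1-(2,4,6-trihydroxyphenyl)ethan-1-one | CC(=O)c1c(O)cc(O)cc1O | starting material
7 | 1-[2,6-dihydroxy-4-(4-methoxybenzyloxy)phenyl]ethan-1-one | CC(=O)c1c(O)cc(OCc2ccc(OC)cc2)cc1O | intermediate
8 | 1-[2-hydroxy-4,6-bis(4-methoxybenzyloxy)phenyl]ethan-1-one | CC(=O)c1c(O)cc(OCc2ccc(OC)cc2)cc1OCc1ccc(OC)cc1 | intermediate
9 | 1-[2,4,6-tris(4-methoxybenzyloxy)phenyl]ethan-1-one | CC(=O)c1c(OCc2ccc(OC)cc2)cc(OCc2ccc(OC)cc2)cc1OCc1ccc(OC)cc1 | intermediate
10 | trimethyl({1-[2,4,6-tris(4-methoxybenzyloxy)phenyl]ethenyl}oxy)silane (not isolated) | C=C(O[Si](C)(C)C)c1c(OCc2ccc(OC)cc2)cc(OCc2ccc(OC)cc2)cc1OCc1ccc(OC)cc1 | intermediate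
11 | 2-bromo-1-[2,4,6-tris(4-methoxybenzyloxy)phenyl]ethan-1-one | BrCC(=O)c1c(OCc2ccc(OC)cc2)cc(OCc2ccc(OC)cc2)cc1OCc1ccc(OC)cc1 | intermediate
12 | 2-acetyl-1-[4-methoxy-2,6-bis(4-methoxybenzyloxy)phenyl]-4-[2,4,6-tris(4-methoxybenzyloxy)phenyl]butane-1,4-dione (racemic) | CC(=O)C(CC(=O)c1c(OCc2ccc(OC)cc2)cc(OCc2ccc(OC)cc2)cc1OCc1ccc(OC)cc1)C(=O)c1c(OCc2ccc(OC)cc2)cc(OC)cc1OCc1ccc(OC)cc1 | intermediate
13 | 2-diazo-1-[4-methoxy-2,6-bis(4-methoxybenzyloxy)phenyl]-4-[2,4,6-tris(4-methoxybenzyloxy)phenyl]butane-1,4-dione | [N-]=[N+]=C(CC(=O)c1c(OCc2ccc(OC)cc2)cc(OCc2ccc(OC)cc2)cc1OCc1ccc(OC)cc1)C(=O)c1c(OCc2ccc(OC)cc2)cc(OC)cc1OCc1ccc(OC)cc1 | intermediate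
14 | (2R,3R)-7-methoxy-5-(4-methoxybenzyloxy)-2-(4-methoxyphenyl)-3-{2-oxo-2-[2,4,6-tris(4-methoxybenzyloxy)phenyl]ethyl}chroman-4-one | O=C(C[C@H]1C(=O)c2c(OCc3ccc(OC)cc3)cc(OC)cc2O[C@H]1c1ccc(OC)cc1)c1c(OCc2ccc(OC)cc2)cc(OCc2ccc(OC)cc2)cc1OCc1ccc(OC)cc1 | intermediate
15 | (2R,3R)-7-methoxy-5-(4-methoxybenzyloxy)-2-(4-methoxyphenyl)-3-{4,4,4-trifluoro-1,3-dioxo-1-[2,4,6-tris(4-methoxybenzyloxy)phenyl]butan-2-yl}chroman-4-one (side-chain epimers, not isolated) | O=C(C(C(=O)C(F)(F)F)[C@H]1C(=O)c2c(OCc3ccc(OC)cc3)cc(OC)cc2O[C@H]1c1ccc(OC)cc1)c1c(OCc2ccc(OC)cc2)cc(OCc2ccc(OC)cc2)cc1OCc1ccc(OC)cc1 | intermediate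
16 | (2R,3R)-3-{1-diazo-2-oxo-2-[2,4,6-tris(4-methoxybenzyloxy)phenyl]ethyl}-7-methoxy-5-(4-methoxybenzyloxy)-2-(4-methoxyphenyl)chroman-4-one | [N-]=[N+]=C([C@H]1C(=O)c2c(OCc3ccc(OC)cc3)cc(OC)cc2O[C@H]1c1ccc(OC)cc1)C(=O)c1c(OCc2ccc(OC)cc2)cc(OCc2ccc(OC)cc2)cc1OCc1ccc(OC)cc1 | intermediate
17 | (2R,3R,2''R,3''R)-7''-methoxy-5,7,5''-tris(4-methoxybenzyloxy)-2,2''-bis(4-methoxyphenyl)-[3,3''-bichromane]-4,4''-dione | COc1ccc([C@@H]2Oc3cc(OCc4ccc(OC)cc4)cc(OCc4ccc(OC)cc4)c3C(=O)[C@@H]2[C@H]2C(=O)c3c(OCc4ccc(OC)cc4)cc(OC)cc3O[C@H]2c2ccc(OC)cc2)cc1 | intermediate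
18 | (2R,3R,2''R,3''R)-5,7,5''-trihydroxy-7''-methoxy-2,2''-bis(4-methoxyphenyl)-[3,3''-bichromane]-4,4''-dione (both pyranone rings 2,3-cis) | COc1ccc([C@@H]2Oc3cc(O)cc(O)c3C(=O)[C@@H]2[C@H]2C(=O)c3c(O)cc(OC)cc3O[C@H]2c2ccc(OC)cc2)cc1 | target

**Summary**

Total step count: 13.
Longest linear sequence: 10 steps (steps 4, 5, 6, 7, 8, 9, 10, 11, 12, 13).

**Steps most likely to fail**

Step 10. The carbenoid may be diverted into attack on the ether oxygen followed by [1,2]-shift of the benzyl group, into 1,2-hydride migration from the neighbouring CH2, or it may insert with poor enantiofacial discrimination. The fallback sets out from 3 (with 11 as the electrophile) and comes back at 14; it sets C2 by asymmetric conjugate arylation and C3 by kinetic protonation. Condensation of 3 with dimethylformamide dimethyl acetal (toluene, 100 °C) gives (E)-3-(dimethylamino)-1-[2-hydroxy-4-methoxy-6-(4-methoxybenzyloxy)phenyl]prop-2-en-1-one F1, which closes under mild acid (pyridinium tosylate, toluene, 80 °C) to 7-methoxy-5-(4-methoxybenzyloxy)-4H-chromen-4-one F2. Asymmetric 1,4-addition of 4-methoxyphenylboronic acid (Pd(OCOCF3)2 with the tert-butyl pyridine-oxazoline ligand antipode that gives the 2R series, aqueous dichloroethane, 60 °C) should give (2R)-7-methoxy-5-(4-methoxybenzyloxy)-2-(4-methoxyphenyl)chroman-4-one F3. Its lithium enolate (LiN(SiMe3)2, THF, −78 °C) is alkylated by 11 anti to the C2 aryl group, giving the 2,3-trans ketone (2R,3S)-7-methoxy-5-(4-methoxybenzyloxy)-2-(4-methoxyphenyl)-3-{2-oxo-2-[2,4,6-tris(4-methoxybenzyloxy)phenyl]ethyl}chroman-4-one F4. Double deprotonation (LiN(i-Pr)2, 2.2 equiv, −78 °C) and quench at −78 °C with a hindered phenol should protonate C3 from the face opposite the C2 aryl group and give the cis ketone 14.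

Step 12. The tertiary hydrogen at C3 of unit B may migrate to the carbenoid (1,2-hydride shift), or the catalyst may be mismatched with the resident stereocentres. The fallback sets out from 16 and comes back at 17; it masks that hydrogen and resets C3 of unit B afterwards. Silylation of 16 (t-BuMe2SiOTf, Et3N, CH2Cl2, −78 °C) turns the ketone of unit B into the enol silane (2S)-4-(tert-butyldimethylsilyloxy)-3-{1-diazo-2-oxo-2-[2,4,6-tris(4-methoxybenzyloxy)phenyl]ethyl}-7-methoxy-5-(4-methoxybenzyloxy)-2-(4-methoxyphenyl)-2H-chromene F5 (2S by the sequence rule only; the spatial arrangement at C2 is unchanged). Its dirhodium carbenoid (Rh2(S-PTTL)4, CH2Cl2) is a siloxyvinyl carbenoid without a beta-hydrogen and should insert into the PMB C–H of unit A to give (2R,3R)-3-[(2S)-4-(tert-butyldimethylsilyloxy)-7-methoxy-5-(4-methoxybenzyloxy)-2-(4-methoxyphenyl)-2H-chromen-3-yl]-5,7-bis(4-methoxybenzyloxy)-2-(4-methoxyphenyl)chroman-4-one F6. Protodesilylation (HF·pyridine, THF, −40 °C) should protonate C3 of unit B from the face opposite its C2 aryl group and give 17.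

Step 11. The base may also deprotonate the tertiary C3–H of the cis flavanone, which leads to epimerization to the trans isomer or to beta-elimination of the phenoxide (ring opening). The fallback sets out from 13 and comes back at 15; it moves the base-mediated activation in front of the first ring closure, where no stereocentre exists and only one position is enolizable. Deprotonation of 13 (LiN(SiMe3)2, THF, −78 °C) and acylation with CF3CO2CH2CF3 gives 2-diazo-1-[4-methoxy-2,6-bis(4-methoxybenzyloxy)phenyl]-3-(trifluoroacetyl)-4-[2,4,6-tris(4-methoxybenzyloxy)phenyl]butane-1,4-dione F7. The insertion of step 10 applied to F7 (Rh2(S-PTTL)4, CH2Cl2) should give 15 directly, and the second stage of step 11 (sulfonyl azide, Et3N) then leads to 16 without strong base.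

Further compounds
F1 | step 10 | (E)-3-(dimethylamino)-1-[2-hydroxy-4-methoxy-6-(4-methoxybenzyloxy)phenyl]prop-2-en-1-one | CN(C)/C=C/C(=O)c1c(O)cc(OC)cc1OCc1ccc(OC)cc1
F2 | step 10 | 7-methoxy-5-(4-methoxybenzyloxy)-4H-chromen-4-one | O=c1ccoc2cc(OC)cc(OCc3ccc(OC)cc3)c12
F3 | step 10 | (2R)-7-methoxy-5-(4-methoxybenzyloxy)-2-(4-methoxyphenyl)chroman-4-one | O=C1C[C@H](c2ccc(OC)cc2)Oc2cc(OC)cc(OCc3ccc(OC)cc3)c12
F4 | step 10 | (2R,3S)-7-methoxy-5-(4-methoxybenzyloxy)-2-(4-methoxyphenyl)-3-{2-oxo-2-[2,4,6-tris(4-methoxybenzyloxy)phenyl]ethyl}chroman-4-one | O=C(C[C@@H]1C(=O)c2c(OCc3ccc(OC)cc3)cc(OC)cc2O[C@H]1c1ccc(OC)cc1)c1c(OCc2ccc(OC)cc2)cc(OCc2ccc(OC)cc2)cc1OCc1ccc(OC)cc1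
F5 | step 12 | (2S)-4-(tert-butyldimethylsilyloxy)-3-{1-diazo-2-oxo-2-[2,4,6-tris(4-methoxybenzyloxy)phenyl]ethyl}-7-methoxy-5-(4-methoxybenzyloxy)-2-(4-methoxyphenyl)-2H-chromene | [N-]=[N+]=C(C1=C(O[Si](C)(C)C(C)(C)C)c2c(OCc3ccc(OC)cc3)cc(OC)cc2O[C@H]1c1ccc(OC)cc1)C(=O)c1c(OCc2ccc(OC)cc2)cc(OCc2ccc(OC)cc2)cc1OCc1ccc(OC)cc1
F6 | step 12 | (2R,3R)-3-[(2S)-4-(tert-butyldimethylsilyloxy)-7-methoxy-5-(4-methoxybenzyloxy)-2-(4-methoxyphenyl)-2H-chromen-3-yl]-5,7-bis(4-methoxybenzyloxy)-2-(4-methoxyphenyl)chroman-4-one | COc1ccc([C@@H]2Oc3cc(OCc4ccc(OC)cc4)cc(OCc4ccc(OC)cc4)c3C(=O)[C@@H]2C2=C(O[Si](C)(C)C(C)(C)C)c3c(OCc4ccc(OC)cc4)cc(OC)cc3O[C@H]2c2ccc(OC)cc2)cc1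
F7 | step 11 | 2-diazo-1-[4-methoxy-2,6-bis(4-methoxybenzyloxy)phenyl]-3-(trifluoroacetyl)-4-[2,4,6-tris(4-methoxybenzyloxy)phenyl]butane-1,4-dione | [N-]=[N+]=C(C(C(=O)C(F)(F)F)C(=O)c1c(OCc2ccc(OC)cc2)cc(OCc2ccc(OC)cc2)cc1OCc1ccc(OC)cc1)C(=O)c1c(OCc2ccc(OC)cc2)cc(OC)cc1OCc1ccc(OC)cc1
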